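Ring B is disconnected at C5–C6 and C9–C10. A catalyst-controlled Diels–Alder reaction between a ring A cyclohexenecarbaldehyde (olefin C5=C10, formyl carbon C15 on C10, C3 masked as a dioxolane) and an (E)-1-(silyloxymethyl)butadiene closes ring B and sets C5, C10 and C9 in one operation. The feature exploited is the contiguous all-cis triad of ring B: H-5, C15 on C10 and C11 on C9 share one face of a cis-fused decalin, which is what suprafacial, formyl-endo addition of an E-diene to a ring olefin delivers. Afterwards the formyl group is reduced to the angular methyl, the C11 hydroxyl steers oxygen to C8, and isofraxidin, the methylene group and the C3 acetate follow.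

Key step: step 6

Remark on numbering: from compound 9 on, drimane numbering is used (ring A = C1–C5 and C10; ring B = C5–C10; C11 = CH2O on C9; C12 = methylene carbon on C8; C15 = carbon on C10; "12-nor" = no carbon on C8). Compounds 2–6 carry spiro numbering, in which spiro C7 becomes C5 and spiro C8 becomes C10.

Assumption: the (S)-configured catalyst is taken to leave the Re face of C10 open, as the formyl C–H···O binding model for 2-substituted enals predicts; the absolute configuration of the route rests on that model.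

Step 1
Reactants: 1 2,2-dimethylcyclohexane-1,3-dione
Product: 2 6,6-dimethyl-1,4-dioxaspiro[4.5]decan-7-one
Conditions: HOCH2CH2OH (1.05 equiv), p-toluenesulfonic acid monohydrate (cat.), benzene, reflux, Dean–Stark
Reagents that add atoms: ethylene glycol, OCCO
Why: Acid-catalysed ketalisation with azeotropic removal of water should stop at the mono-dioxolane, because the remaining carbonyl, flanked by the quaternary carbon and the new ketal, is ketalised far more slowly; no stereocentre is formed.

Step 2
Reactants: 2 6,6-dimethyl-1,4-dioxaspiro[4.5]decan-7-one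
Product: 3 (Z)-8-(hydroxymethylene)-6,6-dimethyl-1,4-dioxaspiro[4.5]decan-7-one (chelated enol form)
Conditions: NaH, HCO2Et, EtOH (cat.), THF, 0 °C to rt; cold dilute HCl work-up
Reagents that add atoms: ethyl formate, CCOC=O
Why: Crossed Claisen condensation (α-formylation) can occur only at the single enolisable CH2 next to the ketone, which places the future C15 on the future C10.

Step 3
Reactants: 3 (Z)-8-(hydroxymethylene)-6,6-dimethyl-1,4-dioxaspiro[4.5]decan-7-one
Product: 4 (E)-8-(isopropoxymethylene)-6,6-dimethyl-1,4-dioxaspiro[4.5]decan-7-one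
Conditions: i-PrI, K2CO3, acetone, reflux
Reagents that add atoms: 2-iodopropane, CC(C)I
Why: O-Alkylation of the vinylogous acid with a secondary iodide and carbonate base should give the vinylogous ester (enol ether), whose double-bond geometry is lost in the next step.

Step 4
Reactants: 4 (E)-8-(isopropoxymethylene)-6,6-dimethyl-1,4-dioxaspiro[4.5]decan-7-one
Product: 6 6,6-dimethyl-1,4-dioxaspiro[4.5]dec-7-ene-8-carbaldehyde, via allylic alcohol 5 (not isolated)
Conditions: LiAlH4, Et2O, 0 °C; then 1 M HCl, THF, 0 °C, brief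
Reagents that add atoms: water, O
Why: 1,2-Hydride reduction of the vinylogous ester followed by acid-induced loss of the allylic hydroxyl and hydrolysis of the resulting alkoxy-allyl cation (1,3-carbonyl transposition) should give the enal much faster than the dioxolane is hydrolysed; the carbinol stereocentre of 5 disappears.

Step 5
Reactants: 7 (E)-penta-2,4-dien-1-ol
Product: 8 (E)-tert-butyl(penta-2,4-dien-1-yloxy)diphenylsilane
Conditions: TBDPSCl, imidazole, CH2Cl2, 0 °C to rt
Reagents that add atoms: tert-butyl(chloro)diphenylsilane, CC(C)(C)[Si](Cl)(c1ccccc1)c1ccccc1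
Why: Imidazole-promoted silylation of the primary alcohol gives a bulky, weakly Lewis-basic ether that should neither bind the boron catalyst nor ionise at the dienyl position, and that is shed later without a separate step.

Step 6
Reactants: 6 6,6-dimethyl-1,4-dioxaspiro[4.5]dec-7-ene-8-carbaldehyde; 8 (E)-tert-butyl(penta-2,4-dien-1-yloxy)diphenylsilane
Product: 9 (5R,9R,10S)-11-(tert-butyldiphenylsilyloxy)-3,3-(ethylenedioxy)-12-nordrim-7-en-15-al (cis-fused; H-5, the C10 formyl group and C11 on one face)
Conditions: (S)-1-(2-methylphenyl)-3,3-diphenyltetrahydro-1H,3H-pyrrolo[1,2-c][1,3,2]oxazaborole (20 mol %), Tf2NH (17 mol %), 8 (3 equiv), CH2Cl2, −78 to −20 °C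
Reagents that add atoms: none
Why: The boron cation binds the formyl oxygen of 6 syn to the formyl hydrogen, lowers the LUMO of the s-trans enal and screens one face of C5=C10 with an aryl group, so that 8 should add from the open Re face of C10 in a concerted, asynchronous [4+2] process; the closest known reaction type is the oxazaborolidinium-catalysed enantioselective Diels–Alder reaction of 2-substituted enals. Ring B closes by intermolecular [4+2] annulation, the free diene terminus C6 bonding to the β-carbon C5 and the substituted terminus C9 to C10. C5 and C10 come out cis because both bonds form on one face of the ring olefin, C9 is set by the E geometry of the diene together with the formyl-endo transition state, which places C11 cis to C15, and the catalyst sets the absolute configuration of all three. The step needs ortho regiochemistry, endo topology and one enantioface: the 1-alkyl diene has its larger HOMO coefficient at C6, which also brings the unhindered diene end to the crowded carbon C5; secondary overlap with the bound formyl group favours endo; the gem-dimethyl group and the achiral dioxolane present identical faces, so nothing in 6 opposes the catalyst. The triflimide is fully bound to the oxazaborolidine, so the dioxolane and the silyl ether should survive.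

Step 7
Reactants: 9 (5R,9R,10S)-11-(tert-butyldiphenylsilyloxy)-3,3-(ethylenedioxy)-12-nordrim-7-en-15-al
Product: 11 (5R,9R,10R)-3,3-(ethylenedioxy)-12-nordrim-7-en-11-ol, via hydrazone 10 (not isolated)
Conditions: N2H4·H2O, KOH, diethylene glycol, 130 °C then 200 °C
Reagents that add atoms: none
Why: Wolff–Kishner reduction (Huang-Minlon procedure) of the non-enolisable angular aldehyde should give the C15 methyl group with C10 untouched, the ketal and the isolated olefin are inert to base, and hot alkali cleaves the primary TBDPS ether in the same operation.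

Step 8
Reactants: 11 (5R,9R,10R)-3,3-(ethylenedioxy)-12-nordrim-7-en-11-ol
Product: 14 (5R,8R,9R,10R)-3,3-(ethylenedioxy)-12-nordrimane-8,11-diol, via dimethylsilyl ether 12 (not isolated), via cyclic siloxane 13 (not isolated)
Conditions: (HMe2Si)2NH, 60 °C, evaporate; Pt2(dvds)3 (dvds = 1,3-divinyltetramethyldisiloxane, zerovalent platinum, 0.5 mol %), toluene, 60 °C; then 30% H2O2, KF, KHCO3, THF/MeOH, 40 °C
Reagents that add atoms: hydrogen peroxide, OO
Why: Intramolecular hydrosilylation followed by Tamao–Fleming oxidation: the Si–H tethered to O11 can reach the C7=C8 olefin only through a five-membered ring (5-exo), so silicon and then oxygen should end on C8 and not on C7, cis to C11 (syn addition, oxidation with retention); the C8 stereocentre is removed in step 10.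

Step 9
Reactants: 14 (5R,8R,9R,10R)-3,3-(ethylenedioxy)-12-nordrimane-8,11-diol; 15 isofraxidin (7-hydroxy-6,8-dimethoxy-2H-chromen-2-one)
Product: 16 7-{[(5R,8R,9R,10R)-3,3-(ethylenedioxy)-8-hydroxy-12-nordriman-11-yl]oxy}-6,8-dimethoxy-2H-chromen-2-one
Conditions: PPh3, diisopropyl azodicarboxylate, THF, 0 to 45 °C
Reagents that add atoms: none
Why: Mitsunobu etherification: the oxyphosphonium ion should form at the primary C11 hydroxyl and be displaced by the acidic phenol in an SN2 step, while the hindered secondary C8 hydroxyl stays free and no stereocentre is touched.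

Step 10
Reactants: 16 7-{[(5R,8R,9R,10R)-3,3-(ethylenedioxy)-8-hydroxy-12-nordriman-11-yl]oxy}-6,8-dimethoxy-2H-chromen-2-one
Product: 17 7-{[(5R,9R,10R)-3,3-(ethylenedioxy)-8-oxo-12-nordriman-11-yl]oxy}-6,8-dimethoxy-2H-chromen-2-one
Conditions: Dess–Martin periodinane (1,1,1-triacetoxy-1,1-dihydro-1,2-benziodoxol-3(1H)-one), NaHCO3, CH2Cl2, 0 °C to rt
Reagents that add atoms: none
Why: Dess–Martin oxidation under buffered, non-basic conditions should give the C8 ketone without enolisation toward C9, so the β-aryloxy group is not eliminated and C9 is not epimerised.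

Step 11
Reactants: 17 7-{[(5R,9R,10R)-3,3-(ethylenedioxy)-8-oxo-12-nordriman-11-yl]oxy}-6,8-dimethoxy-2H-chromen-2-one
Product: 18 7-{[(5R,9R,10R)-3,3-(ethylenedioxy)drim-8(12)-en-11-yl]oxy}-6,8-dimethoxy-2H-chromen-2-one
Conditions: Zn, CH2Br2, TiCl4, THF (reagent pre-formed, −40 to 5 °C); then 17, CH2Cl2, 0 °C to rt
Reagents that add atoms: dibromomethane, BrCBr
Why: Takai–Lombardo methylenation uses a non-basic zinc–titanium methylene reagent that reacts with ketones but not with esters or lactones, so the coumarin, the β-aryloxy group and the α-stereocentre C9 should be left alone.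

Step 12
Reactants: 18 7-{[(5R,9R,10R)-3,3-(ethylenedioxy)drim-8(12)-en-11-yl]oxy}-6,8-dimethoxy-2H-chromen-2-one
Product: 19 7-{[(5R,9R,10R)-3-oxodrim-8(12)-en-11-yl]oxy}-6,8-dimethoxy-2H-chromen-2-one
Conditions: pyridinium p-toluenesulfonate, acetone/H2O, 55 °C
Reagents that add atoms: water, O
Why: Mild acid-catalysed ketal hydrolysis is helped by strain relief next to the quaternary C4, and these conditions should not isomerise the exocyclic olefin or affect the aryl ether or the lactone.

Step 13
Reactants: 19 7-{[(5R,9R,10R)-3-oxodrim-8(12)-en-11-yl]oxy}-6,8-dimethoxy-2H-chromen-2-one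
Product: 20 7-{[(3S,5R,9R,10R)-3-hydroxydrim-8(12)-en-11-yl]oxy}-6,8-dimethoxy-2H-chromen-2-one (3-OH trans to H-5 and C15)
Conditions: NaBH4, MeOH/THF, −20 to 0 °C
Reagents that add atoms: none
Why: Borohydride reduction: the small hydride should attack C3 axially from the convex face that carries H-5 and C15, away from the axial C4 methyl and the folded ring B, which sets C3 as the equatorial (3S) alcohol in the manner of 4,4-dimethyl-3-oxo terpenoids and cis-fused 3-oxo steroids, while the lactone is not reduced at this temperature.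

Step 14
Reactants: 20 7-{[(3S,5R,9R,10R)-3-hydroxydrim-8(12)-en-11-yl]oxy}-6,8-dimethoxy-2H-chromen-2-one
Product: 21 7-{[(3S,5R,9R,10R)-3-acetoxydrim-8(12)-en-11-yl]oxy}-6,8-dimethoxy-2H-chromen-2-one (CNP0270939.1)
Conditions: Ac2O, pyridine, 4-(dimethylamino)pyridine (cat.), CH2Cl2, rt
Reagents that add atoms: acetic anhydride, CC(=O)OC(C)=O
Why: Nucleophile-catalysed acylation of the equatorial secondary alcohol proceeds with retention at C3 and should give the target.

Compound list

1 | 2,2-dimethylcyclohexane-1,3-dione | CC1(C)C(=O)CCCC1=O | starting material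
2 | 6,6-dimethyl-1,4-dioxaspiro[4.5]decan-7-one | O=C1CCCC2(OCCO2)C1(C)C | intermediate
3 | (Z)-8-(hydroxymethylene)-6,6-dimethyl-1,4-dioxaspiro[4.5]decan-7-one (chelated enol form) | O=C1/C(=C\O)CCC2(OCCO2)C1(C)C | intermediate
4 | (E)-8-(isopropoxymethylene)-6,6-dimethyl-1,4-dioxaspiro[4.5]decan-7-one | O=C1/C(=C/OC(C)C)CCC2(OCCO2)C1(C)C | intermediate
5 | (E)-8-(isopropoxymethylene)-6,6-dimethyl-1,4-dioxaspiro[4.5]decan-7-ol, racemic at the carbinol carbon, not isolated | OC1/C(=C/OC(C)C)CCC2(OCCO2)C1(C)C | intermediate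
6 | 6,6-dimethyl-1,4-dioxaspiro[4.5]dec-7-ene-8-carbaldehyde (ring A enal) | O=CC1=CC(C)(C)C2(OCCO2)CC1 | intermediate
7 | (E)-penta-2,4-dien-1-ol | C=C/C=C/CO | starting material
8 | (E)-tert-butyl(penta-2,4-dien-1-yloxy)diphenylsilane | C=C/C=C/CO[Si](c1ccccc1)(c1ccccc1)C(C)(C)C | intermediate
9 | (5R,9R,10S)-11-(tert-butyldiphenylsilyloxy)-3,3-(ethylenedioxy)-12-nordrim-7-en-15-al, cis-fused, H-5, CHO and C11 on one face | C1=CC[C@H]2C(C)(C)C3(OCCO3)CC[C@@]2(C=O)[C@@H]1CO[Si](c1ccccc1)(c1ccccc1)C(C)(C)C | intermediate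
10 | (E)-hydrazone of 9 at C15, (5R,9R,10S), not isolated | C1=CC[C@H]2C(C)(C)C3(OCCO3)CC[C@@]2(/C=N/N)[C@@H]1CO[Si](c1ccccc1)(c1ccccc1)C(C)(C)C | intermediate
11 | (5R,9R,10R)-3,3-(ethylenedioxy)-12-nordrim-7-en-11-ol, cis-fused, H-5, C15 methyl and CH2OH on one face | C1=CC[C@H]2C(C)(C)C3(OCCO3)CC[C@@]2(C)[C@@H]1CO | intermediate
12 | O-dimethylsilyl (Si–H) ether of 11, not isolated | C1=CC[C@H]2C(C)(C)C3(OCCO3)CC[C@@]2(C)[C@@H]1CO[SiH](C)C | intermediate
13 | (5R,8R,9R,10R)-cyclic siloxane, 2,2-dimethyl-1-oxa-2-silacyclopentane cis-fused to ring B (Si on C8, O on C11), not isolated | [C@@H]14CC[C@H]2C(C)(C)C3(OCCO3)CC[C@@]2(C)[C@@H]1CO[Si]4(C)C | intermediate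
14 | (5R,8R,9R,10R)-3,3-(ethylenedioxy)-12-nordrimane-8,11-diol, 8-OH cis to C11 | O[C@@H]1CC[C@H]2C(C)(C)C3(OCCO3)CC[C@@]2(C)[C@@H]1CO | intermediate
15 | isofraxidin (7-hydroxy-6,8-dimethoxy-2H-chromen-2-one) | COc1cc2ccc(=O)oc2c(OC)c1O | starting material
16 | 7-{[(5R,8R,9R,10R)-3,3-(ethylenedioxy)-8-hydroxy-12-nordriman-11-yl]oxy}-6,8-dimethoxy-2H-chromen-2-one | O[C@@H]1CC[C@H]2C(C)(C)C3(OCCO3)CC[C@@]2(C)[C@@H]1COc1c(OC)cc2ccc(=O)oc2c1OC | intermediate
17 | 7-{[(5R,9R,10R)-3,3-(ethylenedioxy)-8-oxo-12-nordriman-11-yl]oxy}-6,8-dimethoxy-2H-chromen-2-one | O=C1CC[C@H]2C(C)(C)C3(OCCO3)CC[C@@]2(C)[C@@H]1COc1c(OC)cc2ccc(=O)oc2c1OC | intermediate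
18 | 7-{[(5R,9R,10R)-3,3-(ethylenedioxy)drim-8(12)-en-11-yl]oxy}-6,8-dimethoxy-2H-chromen-2-one | C=C1CC[C@H]2C(C)(C)C3(OCCO3)CC[C@@]2(C)[C@@H]1COc1c(OC)cc2ccc(=O)oc2c1OC | intermediate
19 | 7-{[(5R,9R,10R)-3-oxodrim-8(12)-en-11-yl]oxy}-6,8-dimethoxy-2H-chromen-2-one | C=C1CC[C@H]2C(C)(C)C(=O)CC[C@@]2(C)[C@@H]1COc1c(OC)cc2ccc(=O)oc2c1OC | intermediate
20 | 7-{[(3S,5R,9R,10R)-3-hydroxydrim-8(12)-en-11-yl]oxy}-6,8-dimethoxy-2H-chromen-2-one | C=C1CC[C@H]2C(C)(C)[C@@H](O)CC[C@@]2(C)[C@@H]1COc1c(OC)cc2ccc(=O)oc2c1OC | intermediate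
21 | 7-{[(3S,5R,9R,10R)-3-acetoxydrim-8(12)-en-11-yl]oxy}-6,8-dimethoxy-2H-chromen-2-one, equivalently 7-{[(1R,4aR,6S,8aR)-6-acetoxy-5,5,8a-trimethyl-2-methylenedecahydronaphthalen-1-yl]methoxy}-6,8-dimethoxy-2H-chromen-2-one | C=C1CC[C@H]2C(C)(C)[C@@H](OC(C)=O)CC[C@@]2(C)[C@@H]1COc1c(OC)cc2ccc(=O)oc2c1OC | target

Total step count: 14.
Longest linear sequence: 13 steps (steps 1–4 and 6–14, from 1 to 21); step 5 is the one-step side branch to the diene.

Steps most likely to fail

Step 6. The cycloaddition may stall because the β-carbon C5 is neopentyl, the diene may oligomerise faster than it adds, the dioxolane may tie up the boron cation, or endo and enantioface selectivity may erode at the temperature needed for turnover. The fallback gives up catalyst control of absolute configuration and resolves later. It sets out from 6 and 8: EtAlCl2 (1.1 equiv, CH2Cl2, −78 to 0 °C) or, failing that, high pressure without a Lewis acid should give the racemic endo adduct F1. Wolff–Kishner reduction as in step 7 converts it into the racemic alcohol F2. Acylation with (1S)-camphanic chloride (pyridine, 4-(dimethylamino)pyridine, CH2Cl2) gives the wanted camphanate F3 and the diastereomeric camphanate F4, to be separated by chromatography or crystallisation. Saponification of F3 (LiOH, THF/H2O) comes back to the route at 11.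

Step 11. The β-aryloxy ketone may lose isofraxidin by β-elimination, C9 may epimerise through the enol, or the methylene reagent may attack the lactone. The fallback installs the olefin before the coumarin is attached. It sets out from 14: TBSCl and imidazole at 0 °C should silylate only the primary hydroxyl to give the mono-silyl ether F5. Dess–Martin oxidation gives the β-silyloxy ketone F6. Methylenation with Cp2TiMe2 (toluene, 65 °C), which is non-basic and now meets no ester, gives the exocyclic olefin F7. Bu4NF in THF frees the homoallylic alcohol F8. Mitsunobu etherification of F8 with 15 (PPh3, diisopropyl azodicarboxylate) comes back to the route at 18.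

Step 9. Displacement at the β-branched carbon C11 by a phenol with two ortho methoxy groups may be too slow, so that the activated alcohol is consumed by the hydrazide by-product or by the neighbouring C8 hydroxyl. The fallback separates activation from displacement. It sets out from 14: TsCl in pyridine at 0 °C should sulfonylate only the primary hydroxyl to give the primary tosylate F9. Heating F9 with 15 and Cs2CO3 in DMF (Williamson etherification with the preformed phenoxide) comes back to the route at 16.

Further compounds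

F1 | step 6 | racemic 9 (both enantiomers, relative configuration as in 9) | C1=CC[C@H]2C(C)(C)C3(OCCO3)CC[C@@]2(C=O)[C@@H]1CO[Si](c1ccccc1)(c1ccccc1)C(C)(C)C.C1=CC[C@@H]2C(C)(C)C3(OCCO3)CC[C@]2(C=O)[C@H]1CO[Si](c1ccccc1)(c1ccccc1)C(C)(C)C
F2 | step 6 | racemic 11 (both enantiomers, relative configuration as in 11) | C1=CC[C@H]2C(C)(C)C3(OCCO3)CC[C@@]2(C)[C@@H]1CO.C1=CC[C@@H]2C(C)(C)C3(OCCO3)CC[C@]2(C)[C@H]1CO
F3 | step 6 | (1S,4R)-camphanate ester of 11 | C1=CC[C@H]2C(C)(C)C3(OCCO3)CC[C@@]2(C)[C@@H]1COC(=O)[C@@]14CC[C@@](C)(C(=O)O1)C4(C)C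
F4 | step 6 | (1S,4R)-camphanate ester of the enantiomer of 11 | C1=CC[C@@H]2C(C)(C)C3(OCCO3)CC[C@]2(C)[C@H]1COC(=O)[C@@]14CC[C@@](C)(C(=O)O1)C4(C)C
F5 | step 11 | 11-O-tert-butyldimethylsilyl ether of 14 (8-OH free) | O[C@@H]1CC[C@H]2C(C)(C)C3(OCCO3)CC[C@@]2(C)[C@@H]1CO[Si](C)(C)C(C)(C)C
F6 | step 11 | (5R,9R,10R)-11-(tert-butyldimethylsilyloxy)-3,3-(ethylenedioxy)-12-nordriman-8-one | O=C1CC[C@H]2C(C)(C)C3(OCCO3)CC[C@@]2(C)[C@@H]1CO[Si](C)(C)C(C)(C)C
F7 | step 11 | (5R,9R,10R)-11-(tert-butyldimethylsilyloxy)-3,3-(ethylenedioxy)drim-8(12)-ene | C=C1CC[C@H]2C(C)(C)C3(OCCO3)CC[C@@]2(C)[C@@H]1CO[Si](C)(C)C(C)(C)C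
F8 | step 11 | (5R,9R,10R)-3,3-(ethylenedioxy)drim-8(12)-en-11-ol | C=C1CC[C@H]2C(C)(C)C3(OCCO3)CC[C@@]2(C)[C@@H]1CO
F9 | step 9 | 11-O-p-toluenesulfonate of 14 (8-OH free) | O[C@@H]1CC[C@H]2C(C)(C)C3(OCCO3)CC[C@@]2(C)[C@@H]1COS(=O)(=O)c1ccc(C)cc1
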